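Units of starting material are conserved: at the last reading of Sunday's run, target, other capture product and starting material hold 73.0% of the charge, trapped intermediate reads 0%, and I book the missing 27.0% as self-condensation product.

| setting | Sunday's | eta | delta |
|---|---|---|---|
| starting material | 0.031 M | 0.031 M | 0.031 M |
| first nucleophile | 0.033 M | 0.0217 M | 0.0217 M |
| second nucleophile | 0.0326 M | 0.0330 M | 0.0650 M |
| capture agent | 1.55 mM | 1.55 mM | 1.55 mM |
| remark | run made earlier |  |  |
| time |  | 10 d | 10 d |

Sunday's run (percent of the starting material charged)

| time / h | target / % | other capture product / % | starting material / % | trapped intermediate / % |
|---|---|---|---|---|
| 10.0 | 21.3 | 18.9 | 38.7 | 0 |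
| 20.0 | 30.1 | 26.8 | 18.3 | 0.6 |
| 30.0 | 34.7 | 30.1 | 9.1 | 0 |
| 40.0 | 36.6 | 32.1 | 4.3 | 0 |
| 50.0 | 37.6 | 33.3 | 2.1 | 0 |

(standard deviation of a reading: 0.3 percentage points)

- percent here means starting material units held: one self-condensation product counts as two
- steps under discussion: starting material <-> open intermediate; first nucleophile + open intermediate -> target; second nucleophile + open intermediate -> other capture product; open intermediate + capture agent -> trapped intermediate; 2 starting material -> self-condensation product

* which of these there is most of at the end, counted by the starting material in it, eta (other capture product / target / trapped intermediate / starting material)
* which of these there is most of at the end, counted by the starting material in it, delta (other capture product / target / trapped intermediate / starting material)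
* amount of the one of these that there is most of at the end, in percent of the starting material charged, eta
* amount of the one of these that there is most of at the end, in percent of the starting material charged, delta

Over Sunday's last interval the two capture products gain 2.2 percentage points while starting material loses 2.2 points, so I count what remains as captured too, and the captured total C is 73.0%. Starting material goes on halving every 10.0 h while the nucleophiles are consumed, so I read the opening as the rate-limiting step and carry C unchanged to eta and delta. Trapped intermediate reads 0.6% at its highest, so I drop the capture agent.

What remains is a contest between two amounts, free first nucleophile B and free second nucleophile D, for the same open intermediate. Target forms over other capture product in the ratio s·B/D, where s is the selectivity factor, the log of the fraction of B left over the log of the fraction of D left. Sunday's last reading gives s = 1.14.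

I split C by s·B/D at the charged amounts, which gives other capture product 41.7% in eta and 52.8% in delta. Repeating with amounts halfway through the consumption gives 42.3% in eta and 53.1% in delta. The forecast names other capture product at 42.5% for eta and other capture product at 53.5% for delta, slightly above mine, and it takes “the same 73.5% capture” where I take 73.0%.

Eta ends with other capture product at 42.4% and target at 31.1%; delta ends with other capture product at 53.4% and target at 20.2%.

    starting material ⇌ open intermediate (K = 0.0840, k = 0.0640 h⁻¹)
    first nucleophile + open intermediate → target (k = 1100 M⁻¹ h⁻¹)
    second nucleophile + open intermediate → other capture product (k = 950 M⁻¹ h⁻¹)
    open intermediate + capture agent → trapped intermediate (k = 23.0 M⁻¹ h⁻¹)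
    2 starting material → self-condensation product (k = 0.810 M⁻¹ h⁻¹)

Take delta with 0.087 M of first nucleophile. There s·B/D at the charge is 1.53, above one, so I expect target to lead, and C splits into 44.2% target and 28.8% other capture product. That neighbouring flask ends with 44.6% of target and 29.1% of other capture product.

(The readings are calculated with constants of no real substance; the scatter is artificial.)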